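## Structural features

The target is a diaryl ether of two differently substituted benzene rings. Ring A is a 5-pentylresorcinol (C1 pentyl, C3 OH, C5 OH) whose C6, wedged between the pentyl group and the C5 hydroxyl, carries the ether oxygen. Ring B is a benzoic acid (C1 CO2H) with that oxygen at C2, a methoxy group at C4 and a pentanoyl group at C6. There is no stereocentre, and the 2-acylbenzoic acid is the ring–chain tautomer of a 3-butyl-3-hydroxyphthalide, so ring B can travel one oxidation level lower as a racemic 3-butylphthalide. The fragile points are the electron-rich resorcinol, the keto acid (a photoactive aryl ketone next to a free acid) and the need to keep two free phenols distinct from the ring B methyl ether. The real difficulty is the ether: its oxygen has three ortho neighbours (pentyl and OH on ring A, carboxyl on ring B), so a late aryl–O bond formation is unattractive, and ring A must also be made as a single regioisomer. The key step uses the fact that ring A C6 and its oxygen can be carried as the β-carbon and oxygen of an aryl enol ether. C1 and C6 then come from an enone C=C, C5 from its carbonyl carbon, C2 from a diazo carbon and C3–C4 from a silyl ynol ether, whose polarity matches the 1,3-relation of the two ring A oxygens.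

## Logic of the disconnections

**29 from 28.** No skeletal bond is cut; only the O–Si bond at ring A C3 is removed. Keeping one silyl ether to the end leaves the resorcinol half-masked during the oxidation before it. The forward step must cleave the silyl ether without harming the keto acid, which a buffered fluoride source should do.

**28 from 27.** The C–OH bond at the benzylic lactone carbon (the future acyl carbon of ring B) is cut, so the ketone level is traded for a C–H bond. This hides both the aryl ketone chromophore and the free acid as a plain lactone during the diazo and photochemical steps. The forward step must enolize and oxygenate that one carbon in the presence of a free phenol.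

**27 from 17 and 22.** Ring A is opened at C1–C2, C2–C3, C4–C5 and C5–C6. This is the strategic cut: ring A is built around an ether oxygen that is already in place, so no coupling happens at the crowded oxygen. The two new oxygens arise differentiated (free OH at C5, silyl ether at C3). The forward step needs a clean Wolff rearrangement, capture of the ketene by 22 with the correct orientation, and a substrate without other strong chromophores.

**17 from 15.** The diazo group is removed, leaving a methyl ketone. Diazo transfer to the activated methyl ketone replaces an acid chloride–diazomethane sequence, which is hazardous and prone to dipolar addition at the enone. The forward step must enolize the methyl group in preference to the lactone methine.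

**15 from 8 and 14.** The enol ether O–C(sp2) bond (the future ring A C6–O bond) is cut. The hindered ether is thereby made as an ordinary phenol adding to an unhindered CH carbon that bears a leaving group. The forward step needs attack at carbon rather than at sulfur; the E geometry is expected but is not essential.

**14 from 13.** The S–O bond of the sulfonate is cut, which returns the enol oxygen of a 1,3-dicarbonyl compound. The gain is a precursor with no leaving group that is made in one operation from simple pieces. The forward step must sulfonylate the formyl-derived oxygen, which the hydroxymethylidene ketone tautomer presents.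

**13 from 10 and 11 through 12.** The C–C bond between the future ring A C1 and C5 is cut. Acylating the enamine places the acetyl group unambiguously on the carbon that bears the pentyl chain; direct formylation of the isomeric methyl ketone would not be regioselective. The forward step needs acylation at carbon rather than at nitrogen, and hydrolysis of 12 without loss of the acetyl group.

**10 from 9.** The enamine C–N bond is cut, which leads back to a commodity aldehyde. The forward step needs removal of water and must outrun aldol self-condensation.

**8 from 7.** One O–CH3 bond, the one peri to the lactone carbonyl, is put back. Both ring B oxygens then come from one symmetrical dimethoxyarene and no phenol protection is needed. The forward step must cleave only the methoxy group next to the carbonyl group.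

**7 from 4 through 5 and 6.** The aryl–carboxyl C–C bond and the lactone C–O bond are cut. The carboxyl carbon then comes from carbon dioxide and its position is fixed by the bromine atom. The forward step needs bromine–lithium exchange in the presence of an alkoxide, and ring closure on acidification.

**4 from 2 and 3.** The butyl–carbinol C–C bond is cut, which gives an aldehyde and a simple Grignard reagent. The forward step needs carbonyl addition to be faster than exchange at the aryl bromide.

**2 from 1.** The C–Br bond is cut, which leads to a cheap symmetrical aldehyde. The forward step needs monobromination next to the formyl group and not between the two methoxy groups.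

**22 from 21.** The C(sp)–Si bond is cut. The silyl group on carbon keeps the acetylide and the ynolate monomeric and is removed last. The forward step must cleave the C–Si bond without loss of the O–Si bond.

**21 from 18 and 19 through 20.** The O–Si bond and the C(sp)–O bond are cut, which leads to a commercial silylalkyne and a commercial silyl triflate. The forward step needs oxygen transfer to the acetylide carbon and silylation of 20 on oxygen.

## Other disconnections considered

**Alternative 1: aryne three-component coupling.**
- **Cut:** the ring B C2–O bond and the C1–carboxyl bond.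
- **Forward key step:** CsF would convert 3-(2-butyl-1,3-dioxolan-2-yl)-5-methoxy-2-(trimethylsilyl)phenyl trifluoromethanesulfonate A2 into an aryne under carbon dioxide. The phenoxide of 2,4-bis(benzyloxy)-6-pentylphenol A3 would add at C2 and the C1 aryl anion would take up CO2. This would give 2-[2,4-bis(benzyloxy)-6-pentylphenoxy]-6-(2-butyl-1,3-dioxolan-2-yl)-4-methoxybenzoic acid A1 in a single operation.
- **In favour:** two bonds of the most crowded region form at once. The ketone of A1 is already at the right oxidation level, so the endgame would be only ketal hydrolysis and hydrogenolysis. On convergence and on endgame length this is better than the chosen plan.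
- **Against:**
  - The hindered phenoxide still has to act as the nucleophile at the crowded oxygen.
  - Carbon dioxide can bind the phenoxide reversibly as a carbonate.
  - The orientation of addition rests only on the steric and inductive bias of the dioxolanyl carbon against a remote methoxy group.
  - The aryl anion between the aryloxy group and a quaternary ketal carbon must take CO2 rather than a proton.
  - A2 and A3 each need a multistep preparation.
- **Comparison:** both plans avoid a metal-catalysed coupling (equal). The chosen plan fixes every ring A position by connectivity and polarity, whereas here the regiochemistry depends on aryne distortion. Step count could be similar or slightly lower for the alternative, but more of the risk sits in one step.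

**Alternative 2: pyrone Diels–Alder for ring B.**
- **Cut:** ring B bonds C3–C4 and C5–C6.
- **Forward key step:** 4-[2,4-bis(benzyloxy)-6-pentylphenoxy]-7-butylfuro[3,4-b]pyran-2,5(7H)-dione A5 would add 1,1-dimethoxyethene A6 in an inverse-demand (4+2) reaction. Loss of CO2 and methanol would give 7-[2,4-bis(benzyloxy)-6-pentylphenoxy]-3-butyl-5-methoxy-2-benzofuran-1(3H)-one A4 as the aromatic phthalide.
- **In favour:** the push–pull polarity fixes the regiochemistry, and extrusion of CO2 makes the aromatization irreversible. A6 is a simple ketene acetal. The step is purely thermal, with no diazo compound and no photochemistry, so on operational safety and scale it is better. The aryloxy group would enter A5 by addition–elimination at a vinylogous acid carbon, which avoids an aryl–oxygen coupling just as the chosen plan does (equal).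
- **Against:**
  - Ring A must first be made as the fully substituted phenol A3.
  - A5 is an elaborate bicyclic dione, and its electron-donating 4-aryloxy group should slow an inverse-demand cycloaddition.
  - The lactone methine next to the pyranone is acidic.
  - A4 still needs the same late C3 oxidation plus deprotection as the chosen plan (equal endgame).
- **Comparison:** both are pericyclic cascades ending in an aromatization. The alternative builds the simpler ring B last and leaves the hard ring A substitution pattern to a separate synthesis. The chosen plan should be shorter overall.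

**Alternative 3: Michael–Claisen annulation.**
- **Cut:** ring A bonds C6–C1 and C4–C5.
- **Forward key step:** dimethyl 2-[(3-butyl-5-methoxy-1-oxo-1,3-dihydro-2-benzofuran-7-yl)oxy]propanedioate A8 would be made from phenol 8 by simple O-alkylation. Under NaOMe in methanol A8 would add to (3E)-non-3-en-2-one A9 and the methyl ketone would then condense onto one ester. This would give methyl 1-[(3-butyl-5-methoxy-1-oxo-1,3-dihydro-2-benzofuran-7-yl)oxy]-2,4-dioxo-6-pentylcyclohexane-1-carboxylate A7 as the ring A precursor.
- **In favour:** the reagents are cheap and the chemistry is ionic, with no photochemistry or diazo compound (better on safety). The ether oxygen is alkylated at an sp3 carbon, which is the same idea as the chosen plan (equal). Both ring A oxygens appear at once, and A9 is a commodity, so fewer fragment steps are needed (equal or slightly better on step count).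
- **Against:**
  - A7 is not aromatic: the ester must be removed and the dione dehydrogenated, and the oxidants for that threaten the electron-rich ring B.
  - The tertiary aryloxymalonate anion of A8 is a hindered, reversible Michael donor.
  - Methoxide can open the phthalide, although it recloses on acidification.
  - The two ring A hydroxyls arrive undifferentiated and free, so the late C3 oxidation needs a protection step.
- **Comparison:** the chosen plan reaches the aromatic oxidation level directly and differentiates the oxygens. This alternative reaches ring A through classical condensations at the price of an extra aromatization. It is used below as the fallback for the key step.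

Key step: step 12

Assumption: the target is drawn as the open 2-acylbenzoic acid; it and the 3-butyl-3-hydroxyphthalide formed by oxidation at phthalide C3 are ring–chain tautomers of one compound, and all phthalide intermediates are racemic at C3.

## Route

Step 1
Reactants: 1 3,5-dimethoxybenzaldehyde
Product: 2 2-bromo-3,5-dimethoxybenzaldehyde
Conditions: NBS, MeCN, 0 °C to rt
Reagents that add atoms: N-bromosuccinimide, O=C1CCC(=O)N1Br
Why: Electrophilic aromatic bromination; C2 is para to one methoxy group and ortho to the other and is less crowded than C4 between the two methoxy groups, so monobromination next to the formyl group is expected.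

Step 2
Reactants: 2 2-bromo-3,5-dimethoxybenzaldehyde; 3 n-butylmagnesium chloride
Product: 4 1-(2-bromo-3,5-dimethoxyphenyl)pentan-1-ol (racemic)
Conditions: THF, −78 to 0 °C; aq NH4Cl
Reagents that add atoms: none
Why: Grignard addition to the aldehyde, which is much faster than magnesium–bromine exchange at the electron-rich aryl bromide; the carbinol centre forms racemic and is erased in step 13.

Step 3
Reactants: 4 1-(2-bromo-3,5-dimethoxyphenyl)pentan-1-ol
Product: 7 3-butyl-5,7-dimethoxy-2-benzofuran-1(3H)-one (racemic), via aryllithium alkoxide 5 (not isolated), via hydroxy acid 6 (not isolated)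
Conditions: n-BuLi (2.2 equiv), THF, −78 °C; CO2; then 2 M aq HCl, rt
Reagents that add atoms: carbon dioxide, O=C=O
Why: Deprotonation of the alcohol and bromine–lithium exchange give dianion 5, carboxylation and acidification give 6, and the ortho-hydroxyalkyl benzoic acid should close spontaneously to the five-membered lactone.

Step 4
Reactants: 7 3-butyl-5,7-dimethoxy-2-benzofuran-1(3H)-one
Product: 8 3-butyl-7-hydroxy-5-methoxy-2-benzofuran-1(3H)-one (racemic)
Conditions: BCl3, CH2Cl2, −78 to 0 °C; H2O
Reagents that add atoms: none
Why: Chelation-controlled Lewis acid ether cleavage: BCl3 bridges the lactone carbonyl oxygen and the peri C7 methoxy oxygen, so only that methyl group should be removed and the C5 methoxy group should stay.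

Step 5
Reactants: 9 heptanal
Product: 10 4-[(1E)-hept-1-en-1-yl]morpholine
Conditions: morpholine, cat. TsOH, toluene, reflux (Dean–Stark)
Reagents that add atoms: morpholine, C1COCCN1
Why: Enamine condensation with azeotropic removal of water; the E enamine is the expected isomer and its β-carbon is the nucleophile needed in step 6.

Step 6
Reactants: 10 4-[(1E)-hept-1-en-1-yl]morpholine; 11 acetyl chloride
Product: 13 (3Z)-3-(hydroxymethylidene)octan-2-one, via enaminone 12 (not isolated)
Conditions: Et3N, CH2Cl2, 0 °C to rt; then 1 M aq HCl, rt
Reagents that add atoms: water, O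
Why: Stork enamine acylation at the β-carbon gives vinylogous amide 12, and acid hydrolysis releases the β-keto aldehyde, which should sit as the hydrogen-bonded hydroxymethylidene ketone; the acetyl group is placed unambiguously on the carbon that bears the pentyl chain.

Step 7
Reactants: 13 (3Z)-3-(hydroxymethylidene)octan-2-one
Product: 14 2-acetylhept-1-en-1-yl 4-methylbenzenesulfonate (E/Z mixture)
Conditions: TsCl, Et3N, cat. N-methylimidazole, CH2Cl2, 0 °C
Reagents that add atoms: 4-methylbenzenesulfonyl chloride, Cc1ccc(cc1)S(Cl)(=O)=O
Why: O-sulfonylation of the vinylogous acid gives an enol tosylate that behaves as a vinylogous mixed anhydride; its double-bond geometry does not matter because step 8 goes through a rotatable adduct.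

Step 8
Reactants: 8 3-butyl-7-hydroxy-5-methoxy-2-benzofuran-1(3H)-one; 14 2-acetylhept-1-en-1-yl 4-methylbenzenesulfonate
Product: 15 (3E)-3-{[(3-butyl-5-methoxy-1-oxo-1,3-dihydro-2-benzofuran-7-yl)oxy]methylidene}octan-2-one
Conditions: Cs2CO3, MeCN, rt
Reagents that add atoms: none
Why: Nucleophilic vinylic substitution by addition–elimination: the phenoxide adds to the β-carbon of the β-sulfonyloxy enone and tosylate leaves from the enolate adduct, which should settle to the E isomer with the aryloxy group trans to the acetyl group; the crowded ether oxygen is thus set at an unhindered CH carbon.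

Step 9
Reactants: 15 (3E)-3-{[(3-butyl-5-methoxy-1-oxo-1,3-dihydro-2-benzofuran-7-yl)oxy]methylidene}octan-2-one
Product: 17 (3E)-4-[(3-butyl-5-methoxy-1-oxo-1,3-dihydro-2-benzofuran-7-yl)oxy]-1-diazo-3-pentylbut-3-en-2-one, via trifluoroacetyl diketone 16 (not isolated)
Conditions: LiN(SiMe3)2 (1.05 equiv), THF, −78 °C; CF3CO2CH2CF3, −78 °C; aq NH4Cl; then 4-acetamidobenzenesulfonyl azide, Et3N, H2O, MeCN, rt
Reagents that add atoms: 4-acetamidobenzenesulfonyl azide, CC(=O)Nc1ccc(cc1)S(=O)(=O)N=[N+]=[N-]; 2,2,2-trifluoroethyl trifluoroacetate, O=C(OCC(F)(F)F)C(F)(F)F (its trifluoroacetyl group is present in 16 only)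
Why: Detrifluoroacetylative diazo transfer: the kinetic enolate of the methyl ketone is trifluoroacetylated and the activated diketone 16 undergoes Regitz diazo transfer with loss of the trifluoroacetyl group on the sulfonamide; this should give the unsaturated diazoketone without diazomethane and without dipolar addition to the enone, and the tertiary lactone methine should be deprotonated more slowly than the methyl group.

Step 10
Reactants: 18 ethynyltrimethylsilane; 19 triisopropylsilyl trifluoromethanesulfonate
Product: 21 triisopropyl{[(trimethylsilyl)ethynyl]oxy}silane, via lithium silylethynolate 20 (not isolated)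
Conditions: LiN(SiMe3)2, THF, −78 °C; t-BuOOLi (from t-BuOOH and LiN(SiMe3)2), −78 to 0 °C; then 19, −78 to 0 °C
Reagents that add atoms: tert-butyl hydroperoxide, CC(C)(C)OO
Why: Oxidation of a lithium acetylide by lithium tert-butyl peroxide transfers oxygen to the acetylide carbon and gives ynolate 20; the bulky silyl triflate should silylate it on oxygen, the carbon terminus being blocked by the trimethylsilyl group.

Step 11
Reactants: 21 triisopropyl{[(trimethylsilyl)ethynyl]oxy}silane
Product: 22 (triisopropylsilyloxy)ethyne
Conditions: K2CO3 (0.2 equiv), MeOH, 0 °C, short reaction time; pentane extraction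
Reagents that add atoms: none
Why: Methoxide-catalysed protodesilylation of an alkynylsilane; attack at the small trimethylsilyl group on carbon should be much faster than at the hindered triisopropylsilyl group on oxygen.

Step 12
Reactants: 17 (3E)-4-[(3-butyl-5-methoxy-1-oxo-1,3-dihydro-2-benzofuran-7-yl)oxy]-1-diazo-3-pentylbut-3-en-2-one; 22 (triisopropylsilyloxy)ethyne
Product: 27 3-butyl-7-[2-hydroxy-6-pentyl-4-(triisopropylsilyloxy)phenoxy]-5-methoxy-2-benzofuran-1(3H)-one, via vinylketene 23 (not isolated), via 4-vinylcyclobutenone 24 (not isolated), via dienylketene 25 (not isolated), via cyclohexadienone 26 (not isolated)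
Conditions: 22 (2.5 equiv), hν (medium-pressure mercury lamp, Pyrex filter), degassed ClCH2CH2Cl (0.05 M), rt; then 80 °C
Reagents that add atoms: none
Why: Photolysis expels N2 and the alkenyl group migrates from the carbonyl carbon to the diazo carbon (Wolff rearrangement, ring A bond C1–C2), giving vinylketene 23. The electron-rich ynol ether 22 then adds in a polar (2+2) cycloaddition in which its nucleophilic CH terminus bonds to the ketene carbonyl carbon (C4–C5) and its oxygen-bearing carbon to the ketene α-carbon (C2–C3), giving 24. Four-electron electrocyclic opening of 24 breaks the old C2–C5 bond to give dienylketene 25, whose six-electron disrotatory electrocyclization closes ring A through bond C5–C6 to give 26, and enolization gives phenol 27. The closest known reaction type is the Danheiser benzannulation of photochemically generated vinylketenes with siloxyalkynes; heteroaryl diazoketones with the ring heteroatom on the β-carbon are of the same electronic type, but an open-chain β-aryloxy case has no direct precedent. No stereocentre is created, because the sp3 carbon C6 of 26 is lost on tautomerization and phthalide C3 stays racemic. The step needs regiocontrol in the ketene–alkyne union, which the polarity of the partners secures (silyloxy at C3, H at C4, free OH at C5), and it needs the ketene to meet the alkyne before it dimerizes or acylates the product phenol, for which an excess of 22 and dilution are used. The E geometry of 17 puts the aryloxy group on the outside of the cyclizing triene, so ring B should not hinder the closure.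

Step 13
Reactants: 27 3-butyl-7-[2-hydroxy-6-pentyl-4-(triisopropylsilyloxy)phenoxy]-5-methoxy-2-benzofuran-1(3H)-one
Product: 28 3-butyl-3-hydroxy-7-[2-hydroxy-6-pentyl-4-(triisopropylsilyloxy)phenoxy]-5-methoxy-2-benzofuran-1(3H)-one
Conditions: KN(SiMe3)2 (2.3 equiv), THF, −78 °C; 2-(benzenesulfonyl)-3-phenyloxaziridine, −78 °C; aq NH4Cl, then pH 3
Reagents that add atoms: 2-(benzenesulfonyl)-3-phenyloxaziridine, O=S(=O)(c1ccccc1)N1OC1c1ccccc1
Why: Enolate hydroxylation with an N-sulfonyloxaziridine: two equivalents of base give the phenoxide and the extended lactone enolate, the enolate carbon C3 is the more nucleophilic site and takes the electrophilic oxygen, and the resulting hemiketal is the lactol form of the keto acid; this avoids O2 in an ethereal solvent and a separate protection of the phenol.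

Step 14
Reactants: 28 3-butyl-3-hydroxy-7-[2-hydroxy-6-pentyl-4-(triisopropylsilyloxy)phenoxy]-5-methoxy-2-benzofuran-1(3H)-one
Product: 29 2-(2,4-dihydroxy-6-pentylphenoxy)-4-methoxy-6-pentanoylbenzoic acid
Conditions: Bu4NF, AcOH, THF, 0 °C; acidic work-up
Reagents that add atoms: none
Why: Fluoride cleavage of the aryl silyl ether; the acetic acid buffer keeps the liberated resorcinol and the keto acid from base-mediated oxidation or condensation, and the lactol opens to the keto acid drawn for the target.

## Compound list

1 | 3,5-dimethoxybenzaldehyde | COc1cc(C=O)cc(OC)c1 | starting material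
2 | 2-bromo-3,5-dimethoxybenzaldehyde | COc1cc(OC)c(Br)c(C=O)c1 | intermediate
3 | n-butylmagnesium chloride | CCCC[Mg]Cl | starting material
4 | 1-(2-bromo-3,5-dimethoxyphenyl)pentan-1-ol (racemic) | CCCCC(O)c1cc(OC)cc(OC)c1Br | intermediate
5 | lithium 1-(2-lithio-3,5-dimethoxyphenyl)pentan-1-olate (racemic) | CCCCC(O[Li])c1cc(OC)cc(OC)c1[Li] | intermediate (not isolated)
6 | 2-(1-hydroxypentyl)-4,6-dimethoxybenzoic acid (racemic) | CCCCC(O)c1cc(OC)cc(OC)c1C(=O)O | intermediate (not isolated)
7 | 3-butyl-5,7-dimethoxy-2-benzofuran-1(3H)-one (racemic) | CCCCC1OC(=O)c2c(OC)cc(OC)cc21 | intermediate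
8 | 3-butyl-7-hydroxy-5-methoxy-2-benzofuran-1(3H)-one (racemic) | CCCCC1OC(=O)c2c(O)cc(OC)cc21 | intermediate
9 | heptanal | CCCCCCC=O | starting material
10 | 4-[(1E)-hept-1-en-1-yl]morpholine | CCCCC/C=C/N1CCOCC1 | intermediate
11 | acetyl chloride | CC(Cl)=O | starting material
12 | (3E)-3-(morpholin-4-ylmethylidene)octan-2-one | CC(=O)/C(CCCCC)=C/N1CCOCC1 | intermediate (not isolated)
13 | (3Z)-3-(hydroxymethylidene)octan-2-one (enol form of 2-acetylheptanal) | CC(=O)/C(CCCCC)=C\O | intermediate
14 | 2-acetylhept-1-en-1-yl 4-methylbenzenesulfonate (E/Z mixture, geometry not defined) | CCCCCC(=COS(=O)(=O)c1ccc(C)cc1)C(C)=O | intermediate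
15 | (3E)-3-{[(3-butyl-5-methoxy-1-oxo-1,3-dihydro-2-benzofuran-7-yl)oxy]methylidene}octan-2-one (racemic at phthalide C3) | CC(=O)/C(CCCCC)=C/Oc1cc(OC)cc2c1C(=O)OC2CCCC | intermediate
16 | (5E)-5-{[(3-butyl-5-methoxy-1-oxo-1,3-dihydro-2-benzofuran-7-yl)oxy]methylidene}-1,1,1-trifluorodecane-2,4-dione | O=C(CC(=O)C(F)(F)F)/C(CCCCC)=C/Oc1cc(OC)cc2c1C(=O)OC2CCCC | intermediate (not isolated)
17 | (3E)-4-[(3-butyl-5-methoxy-1-oxo-1,3-dihydro-2-benzofuran-7-yl)oxy]-1-diazo-3-pentylbut-3-en-2-one | O=C(C=[N+]=[N-])/C(CCCCC)=C/Oc1cc(OC)cc2c1C(=O)OC2CCCC | intermediate
18 | ethynyltrimethylsilane | C#C[Si](C)(C)C | starting material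
19 | triisopropylsilyl trifluoromethanesulfonate | CC(C)[Si](OS(=O)(=O)C(F)(F)F)(C(C)C)C(C)C | starting material
20 | lithium 2-(trimethylsilyl)ethynolate | C[Si](C)(C)C#C[O-].[Li+] | intermediate (not isolated)
21 | triisopropyl{[(trimethylsilyl)ethynyl]oxy}silane | C[Si](C)(C)C#CO[Si](C(C)C)(C(C)C)C(C)C | intermediate
22 | (triisopropylsilyloxy)ethyne | C#CO[Si](C(C)C)(C(C)C)C(C)C | intermediate
23 | (3E)-4-[(3-butyl-5-methoxy-1-oxo-1,3-dihydro-2-benzofuran-7-yl)oxy]-3-pentylbuta-1,3-dien-1-one | O=C=C/C(CCCCC)=C/Oc1cc(OC)cc2c1C(=O)OC2CCCC | intermediate (not isolated)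
24 | 4-{(1E)-1-[(3-butyl-5-methoxy-1-oxo-1,3-dihydro-2-benzofuran-7-yl)oxy]hept-1-en-2-yl}-3-(triisopropylsilyloxy)cyclobut-2-en-1-one | O=C1C=C(O[Si](C(C)C)(C(C)C)C(C)C)C1/C(CCCCC)=C/Oc1cc(OC)cc2c1C(=O)OC2CCCC | intermediate (not isolated)
25 | (3E,5E)-6-[(3-butyl-5-methoxy-1-oxo-1,3-dihydro-2-benzofuran-7-yl)oxy]-5-pentyl-3-(triisopropylsilyloxy)hexa-1,3,5-trien-1-one | O=C=C/C(O[Si](C(C)C)(C(C)C)C(C)C)=C\C(CCCCC)=C\Oc1cc(OC)cc2c1C(=O)OC2CCCC | intermediate (not isolated)
26 | 6-[(3-butyl-5-methoxy-1-oxo-1,3-dihydro-2-benzofuran-7-yl)oxy]-5-pentyl-3-(triisopropylsilyloxy)cyclohexa-2,4-dien-1-one (mixture of stereoisomers) | O=C1C=C(O[Si](C(C)C)(C(C)C)C(C)C)C=C(CCCCC)C1Oc1cc(OC)cc2c1C(=O)OC2CCCC | intermediate (not isolated)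
27 | 3-butyl-7-[2-hydroxy-6-pentyl-4-(triisopropylsilyloxy)phenoxy]-5-methoxy-2-benzofuran-1(3H)-one (racemic) | CCCCCc1cc(O[Si](C(C)C)(C(C)C)C(C)C)cc(O)c1Oc1cc(OC)cc2c1C(=O)OC2CCCC | intermediate
28 | 3-butyl-3-hydroxy-7-[2-hydroxy-6-pentyl-4-(triisopropylsilyloxy)phenoxy]-5-methoxy-2-benzofuran-1(3H)-one (lactol form of the keto acid) | CCCCCc1cc(O[Si](C(C)C)(C(C)C)C(C)C)cc(O)c1Oc1cc(OC)cc2c1C(=O)OC2(O)CCCC | intermediate
29 | 2-(2,4-dihydroxy-6-pentylphenoxy)-4-methoxy-6-pentanoylbenzoic acid | CCCCCc1cc(O)cc(O)c1Oc1cc(OC)cc(C(=O)CCCC)c1C(=O)O | target

## Step count and least certain steps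

Total step count: 14. Longest linear sequence: 9 steps (1, 2, 3, 4, 8, 9, 12, 13, 14).

**Step 12 (key step).** The photogenerated vinylketene may be diverted before it meets the alkyne. Possible diversions are photochemical cleavage of the aryl vinyl ether, ketene dimerization and acylation of the product phenol by unreacted ketene. The thermal stage may also stall at the cyclobutenone, because the β-aryloxy group alters the electronics of both electrocyclic steps.

The fallback builds ring A by ionic annulation without photochemistry. It sets out from 8 and comes back at 27. O-Alkylation of 8 with dimethyl 2-bromopropanedioate (K2CO3, acetone) would give dimethyl 2-[(3-butyl-5-methoxy-1-oxo-1,3-dihydro-2-benzofuran-7-yl)oxy]propanedioate F1 as the Michael donor. Michael–Claisen annulation of F1 with (3E)-non-3-en-2-one A9 under NaOMe in MeOH would give methyl 1-[(3-butyl-5-methoxy-1-oxo-1,3-dihydro-2-benzofuran-7-yl)oxy]-2,4-dioxo-6-pentylcyclohexane-1-carboxylate F2 after acidification. Saponification of F2, decarboxylation and acidification, which recloses the lactone, would give 4-[(3-butyl-5-methoxy-1-oxo-1,3-dihydro-2-benzofuran-7-yl)oxy]-5-pentylcyclohexane-1,3-dione F3 as a mixture of stereoisomers. Dehydrogenation of F3 over Pd on carbon in refluxing mesitylene would give 3-butyl-7-(2,4-dihydroxy-6-pentylphenoxy)-5-methoxy-2-benzofuran-1(3H)-one F4 with both ring A hydroxyls free. Silylation of the less hindered C3 hydroxyl of F4 with one equivalent of i-Pr3SiCl and imidazole would give 27.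

**Step 9.** Proton abstraction at the phthalide C3 methine may compete with enolization of the methyl ketone, because the two sites are of similar acidity. That would lead to acylation at the wrong carbon or to recovered 15.

The fallback needs no strong base. It sets out from 15 and comes back at 17. Condensation of 15 with N,N-dimethylformamide dimethyl acetal (neat, 80 °C) would give (1E,4E)-4-{[(3-butyl-5-methoxy-1-oxo-1,3-dihydro-2-benzofuran-7-yl)oxy]methylidene}-1-(dimethylamino)non-1-en-3-one F5 as a crude enaminone. Reaction of F5 with 4-acetamidobenzenesulfonyl azide in MeCN transfers the diazo group with loss of the N-sulfonylformamidine and would give 17.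

**Step 11.** Methanolysis may cleave the O–Si bond together with, or in place of, the C–Si bond, because a silyl ynol ether behaves like the silyl ester of a strong acid. The volatile product may also be lost on concentration.

The fallback moves the desilylation to the arene. It sets out from 21 and comes back at 27. Compound 21 would be used as the ketenophile with 17 under the conditions of step 12, which would give 3-butyl-7-[2-hydroxy-6-pentyl-4-(triisopropylsilyloxy)-3-(trimethylsilyl)phenoxy]-5-methoxy-2-benzofuran-1(3H)-one F6 with the trimethylsilyl group at ring A C4. Ipso-protodesilylation of the electron-rich arene F6 with CF3CO2H in CH2Cl2 at 0 °C would give 27.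

**Step 13.** Dianion formation may be incomplete, the electron-rich phenoxide may be oxidized, or the enolate may add to the sulfonylimine by-product.

The fallback protects first and then oxidizes. It sets out from 27 and comes back at 29. Silylation of 27 with 19 and 2,6-lutidine would give 3-butyl-5-methoxy-7-[2-pentyl-4,6-bis(triisopropylsilyloxy)phenoxy]-2-benzofuran-1(3H)-one F7 with no free phenol. Enolization of F7 with KN(SiMe3)2 and oxygenation with O2, followed by P(OEt)3, would give 3-butyl-3-hydroxy-5-methoxy-7-[2-pentyl-4,6-bis(triisopropylsilyloxy)phenoxy]-2-benzofuran-1(3H)-one F8 as the lactol. Treatment of F8 with Bu4NF and AcOH would remove both silyl groups and give 29.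

## Further compounds

F1 | step 12 | dimethyl 2-[(3-butyl-5-methoxy-1-oxo-1,3-dihydro-2-benzofuran-7-yl)oxy]propanedioate | COC(=O)C(Oc1cc(OC)cc2c1C(=O)OC2CCCC)C(=O)OC
F2 | step 12 | methyl 1-[(3-butyl-5-methoxy-1-oxo-1,3-dihydro-2-benzofuran-7-yl)oxy]-2,4-dioxo-6-pentylcyclohexane-1-carboxylate | COC(=O)C1(Oc2cc(OC)cc3c2C(=O)OC3CCCC)C(=O)CC(=O)CC1CCCCC
F3 | step 12 | 4-[(3-butyl-5-methoxy-1-oxo-1,3-dihydro-2-benzofuran-7-yl)oxy]-5-pentylcyclohexane-1,3-dione | O=C1CC(=O)C(Oc2cc(OC)cc3c2C(=O)OC3CCCC)C(CCCCC)C1
F4 | step 12 | 3-butyl-7-(2,4-dihydroxy-6-pentylphenoxy)-5-methoxy-2-benzofuran-1(3H)-one | CCCCCc1cc(O)cc(O)c1Oc1cc(OC)cc2c1C(=O)OC2CCCC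
F5 | step 9 | (1E,4E)-4-{[(3-butyl-5-methoxy-1-oxo-1,3-dihydro-2-benzofuran-7-yl)oxy]methylidene}-1-(dimethylamino)non-1-en-3-one | CN(C)/C=C/C(=O)/C(CCCCC)=C/Oc1cc(OC)cc2c1C(=O)OC2CCCC
F6 | step 11 | 3-butyl-7-[2-hydroxy-6-pentyl-4-(triisopropylsilyloxy)-3-(trimethylsilyl)phenoxy]-5-methoxy-2-benzofuran-1(3H)-one | CCCCCc1cc(O[Si](C(C)C)(C(C)C)C(C)C)c([Si](C)(C)C)c(O)c1Oc1cc(OC)cc2c1C(=O)OC2CCCC
F7 | step 13 | 3-butyl-5-methoxy-7-[2-pentyl-4,6-bis(triisopropylsilyloxy)phenoxy]-2-benzofuran-1(3H)-one | CCCCCc1cc(O[Si](C(C)C)(C(C)C)C(C)C)cc(O[Si](C(C)C)(C(C)C)C(C)C)c1Oc1cc(OC)cc2c1C(=O)OC2CCCC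
F8 | step 13 | 3-butyl-3-hydroxy-5-methoxy-7-[2-pentyl-4,6-bis(triisopropylsilyloxy)phenoxy]-2-benzofuran-1(3H)-one | CCCCCc1cc(O[Si](C(C)C)(C(C)C)C(C)C)cc(O[Si](C(C)C)(C(C)C)C(C)C)c1Oc1cc(OC)cc2c1C(=O)OC2(O)CCCC
A1 | alternative 1 | 2-[2,4-bis(benzyloxy)-6-pentylphenoxy]-6-(2-butyl-1,3-dioxolan-2-yl)-4-methoxybenzoic acid | CCCCCc1cc(OCc2ccccc2)cc(OCc2ccccc2)c1Oc1cc(OC)cc(C2(CCCC)OCCO2)c1C(=O)O
A2 | alternative 1 | 3-(2-butyl-1,3-dioxolan-2-yl)-5-methoxy-2-(trimethylsilyl)phenyl trifluoromethanesulfonate | CCCCC1(OCCO1)c1cc(OC)cc(OS(=O)(=O)C(F)(F)F)c1[Si](C)(C)C
A3 | alternative 1 | 2,4-bis(benzyloxy)-6-pentylphenol | CCCCCc1cc(OCc2ccccc2)cc(OCc2ccccc2)c1O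
A4 | alternative 2 | 7-[2,4-bis(benzyloxy)-6-pentylphenoxy]-3-butyl-5-methoxy-2-benzofuran-1(3H)-one | CCCCCc1cc(OCc2ccccc2)cc(OCc2ccccc2)c1Oc1cc(OC)cc2c1C(=O)OC2CCCC
A5 | alternative 2 | 4-[2,4-bis(benzyloxy)-6-pentylphenoxy]-7-butylfuro[3,4-b]pyran-2,5(7H)-dione | CCCCCc1cc(OCc2ccccc2)cc(OCc2ccccc2)c1OC1=CC(=O)OC2=C1C(=O)OC2CCCC
A6 | alternative 2 | 1,1-dimethoxyethene | C=C(OC)OC
A7 | alternative 3 | methyl 1-[(3-butyl-5-methoxy-1-oxo-1,3-dihydro-2-benzofuran-7-yl)oxy]-2,4-dioxo-6-pentylcyclohexane-1-carboxylate | COC(=O)C1(Oc2cc(OC)cc3c2C(=O)OC3CCCC)C(=O)CC(=O)CC1CCCCC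
A8 | alternative 3 | dimethyl 2-[(3-butyl-5-methoxy-1-oxo-1,3-dihydro-2-benzofuran-7-yl)oxy]propanedioate | COC(=O)C(Oc1cc(OC)cc2c1C(=O)OC2CCCC)C(=O)OC
A9 | alternative 3 | (3E)-non-3-en-2-one | CCCCC/C=C/C(C)=O
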